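## Retrosynthetic overview

1. Target 19 ⇐ Stille coupling of (Z)-β-iodo acid 16 with AcOCH2SnBu3 (brings C16 and the acetate) ⇐ anti-hydroiodination of ynoic acid 15 ⇐ carboxylation (C15) of terminal alkyne 13; C17 comes from a Wittig reaction on a C8 ketone.
2. The C8 ketone and the C11–C14 butynyl chain arise together by Eschenmoser–Tanabe fragmentation of the 8,14-epoxy-13-ketone of a tricyclic enone: ring C of a podocarpane is unzipped.
3. Key step: Birch reduction and hydrolysis of the anisole ring of 13-methoxy-ent-podocarpa-8,11,13-triene 6 destroys the aromatic ring, gives enone 9 and sets C9.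
4. Tricycle 6 ⇐ enantioselective proton-initiated polyene cyclisation of homogeranyl anisole 4 (sets C5 and C10) ⇐ 3-methoxybenzyl chloride + geranyl chloride.
5. Ring order: the aromatic ring is bought; ring A, then ring B, form in the cyclisation; the aromatic ring C is then dearomatised and opened, leaving the A/B decalin.

Assumption: the (S)-configured BINOL mono-ether/SnCl4 acid is taken to give the 5R,10R series (its mirror image being the one that leads to the natural 5S,10S podocarpatrienes); if the sense proved opposite, the (R)-ligand would be used.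

## Route

Step 1
Reactants: 1 3-methoxybenzyl chloride; 2 geranyl chloride
Product: 4 1-[(3E)-4,8-dimethylnona-3,7-dien-1-yl]-3-methoxybenzene, via 3-methoxybenzylmagnesium chloride 3 (not isolated)
Conditions: Mg, Et2O, 0 °C to rt (slow addition of 1); then 2, Li2CuCl4 (2 mol %), THF, 0 °C
Reagents that add atoms: none
Why: Copper-catalysed Kochi-type coupling of a benzylic Grignard reagent with a primary allylic chloride takes place at the α-carbon with retention of the E-alkene, and no stereocentre is formed.

Step 2
Reactants: 4 1-[(3E)-4,8-dimethylnona-3,7-dien-1-yl]-3-methoxybenzene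
Product: 6 13-methoxy-ent-podocarpa-8,11,13-triene [(4aR,10aR)-7-methoxy-1,1,4a-trimethyl-1,2,3,4,4a,9,10,10a-octahydrophenanthrene], via monocyclic arene 5 (not isolated)
Conditions: (S)-2-(2-fluorobenzyloxy)-2′-hydroxy-1,1′-binaphthyl (1.1 equiv), SnCl4 (1.0 equiv), toluene, −78 °C, 3 d; then CF3CO2H, SnCl4, CH2Cl2, −78 °C
Reagents that add atoms: none
Why: Enantioselective proton-initiated biomimetic polyene cyclisation with a chiral Lewis-acid-assisted Brønsted acid: the BINOL–SnCl4 acid protonates one face of the terminal isopropylidene group and ring A closes through a chair to fix C5, then the achiral acid re-ionises C10 and the anisole ring (para to OMe) closes ring B through a chair so that the C10 methyl ends anti to H5 (trans ring fusion).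

Step 3
Reactants: 6 13-methoxy-ent-podocarpa-8,11,13-triene
Product: 9 (5R,9R,10R)-podocarp-8(14)-en-13-one (ent series; H9 anti to the C10 methyl), via dienol ether 7 (not isolated), via unconjugated enone 8 (not isolated)
Conditions: Li, NH3(l), THF, t-BuOH, −33 °C; aqueous work-up; then 3 M HCl, MeOH, 60 °C
Reagents that add atoms: water, O
Why: Birch reduction leaves the methoxy and alkyl carbons on the double bonds (1-methoxy-1,4-diene 7), and acid hydrolysis of the enol ether followed by acid-catalysed conjugation gives the enone, the new C9 centre being set under thermodynamic control with H9 anti to the C10 methyl (C11 equatorial on ring B).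

Step 4
Reactants: 9 (5R,9R,10R)-podocarp-8(14)-en-13-one
Product: 10 8,14-epoxy-ent-podocarpan-13-one (epoxide oxygen cis to H9)
Conditions: 30% H2O2, NaOH, MeOH, 0 °C
Reagents that add atoms: hydrogen peroxide, OO
Why: Weitz–Scheffer nucleophilic epoxidation of the β,β-disubstituted enone by hydroperoxide creates C8 and C14 (mainly with the oxygen cis to H9), and both centres are erased in the next step so the diastereomer ratio is irrelevant.

Step 5
Reactants: 10 8,14-epoxy-ent-podocarpan-13-one
Product: 12 15,16,17-trinor-ent-labd-13-yn-8-one [(1S,4aR,8aR)-1-(but-3-yn-1-yl)-5,5,8a-trimethyloctahydronaphthalen-2(1H)-one], via tosylhydrazone 11 (not isolated)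
Conditions: TsNHNH2 (1.05 equiv), AcOH/CH2Cl2 (1:1), −20 °C to rt
Reagents that add atoms: none
Why: Eschenmoser–Tanabe fragmentation of the epoxy ketone tosylhydrazone breaks the C8–C14 bond with loss of N2 and sulfinate to give the C8 ketone and the terminal C13–C14 alkyne, with C9 now α to the ketone and still in its more stable equatorial arrangement.

Step 6
Reactants: 12 15,16,17-trinor-ent-labd-13-yn-8-one
Product: 13 15,16-dinor-ent-labd-8(17)-en-13-yne [(1R,4aR,8aR)-1-(but-3-yn-1-yl)-5,5,8a-trimethyl-2-methylidenedecahydronaphthalene]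
Conditions: Ph3PCH3Br, KN(SiMe3)2, THF/toluene, 0 °C to 70 °C
Reagents that add atoms: methyltriphenylphosphonium bromide, C[P+](c1ccccc1)(c1ccccc1)c1ccccc1.[Br-]
Why: Wittig methylenation converts the hindered C8 ketone into the 8(17)-methylene group, the ylide being too weak a base to deprotonate the alkyne and any epimerisation at C9 returning to the stable (required) configuration.

Step 7
Reactants: 13 15,16-dinor-ent-labd-8(17)-en-13-yne
Product: 15 16-nor-ent-labd-8(17)-en-13-yn-15-oic acid, via lithium acetylide 14 (not isolated)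
Conditions: n-BuLi, THF, −78 °C; CO2 (g), −78 °C to rt; 1 M HCl
Reagents that add atoms: carbon dioxide, O=C=O
Why: Deprotonation of the terminal alkyne and carboxylation of the lithium acetylide with CO2 installs C15 without touching the isolated alkene.

Step 8
Reactants: 15 16-nor-ent-labd-8(17)-en-13-yn-15-oic acid
Product: 16 (13Z)-13-iodo-16-nor-ent-labda-8(17),13-dien-15-oic acid
Conditions: NaI (3 equiv), AcOH, 70 °C
Reagents that add atoms: sodium iodide, [Na+].[I-]
Why: Conjugate addition of iodide to the ynoic acid followed by anti protonation (stereospecific anti-hydroiodination) gives the (Z)-3-iodo-2-enoic acid with iodine cis to CO2H, the medium being only weakly acidic so the 1,1-disubstituted alkene is not protonated.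

Step 9
Reactants: 17 (tributylstannyl)methanol
Product: 18 (acetoxymethyl)tributylstannane
Conditions: Ac2O, pyridine, DMAP (cat.), CH2Cl2, 0 °C to rt
Reagents that add atoms: acetic anhydride, CC(=O)OC(C)=O
Why: Standard DMAP-catalysed O-acetylation of a primary alcohol; the C–Sn bond is inert to these conditions.

Step 10
Reactants: 16 (13Z)-13-iodo-16-nor-ent-labda-8(17),13-dien-15-oic acid; 18 (acetoxymethyl)tributylstannane
Product: 19 (13Z)-16-acetoxy-ent-labda-8(17),13-dien-15-oic acid (target)
Conditions: Pd2(dba)3 (5 mol %), AsPh3 (20 mol %), CuI (10 mol %), NMP, 40 °C; dilute HCl work-up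
Reagents that add atoms: none
Why: Migita–Kosugi–Stille coupling in which the α-oxygenated CH2OAc group is transferred in preference to butyl and the alkenyl iodide reacts with retention, so CH2OAc ends cis to CO2H and the 13Z geometry of the target is fixed.

## Compound list

1 | 3-methoxybenzyl chloride | COc1cccc(CCl)c1 | starting material
2 | geranyl chloride, (2E)-1-chloro-3,7-dimethylocta-2,6-diene | ClC/C=C(\C)CCC=C(C)C | starting material
3 | 3-methoxybenzylmagnesium chloride | COc1cccc(C[Mg]Cl)c1 | intermediate (not isolated)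
4 | 1-[(3E)-4,8-dimethylnona-3,7-dien-1-yl]-3-methoxybenzene | COc1cccc(CC/C=C(\C)CCC=C(C)C)c1 | intermediate
5 | 1-methoxy-3-{2-[(1R)-2,6,6-trimethylcyclohex-2-en-1-yl]ethyl}benzene (main monocyclic olefin isomer) | COc1cccc(CC[C@@H]2C(C)(C)CCC=C2C)c1 | intermediate (not isolated)
6 | 13-methoxy-ent-podocarpa-8,11,13-triene, (5R,10R), trans-fused | COc1ccc2c(c1)CC[C@@H]1C(C)(C)CCC[C@@]21C | intermediate
7 | 13-methoxy-ent-podocarpa-8,12-diene, (5R,10R) | COC1=CCC2=C(C1)CC[C@@H]1C(C)(C)CCC[C@@]21C | intermediate (not isolated)
8 | ent-podocarp-8-en-13-one, (5R,10R) | O=C1CCC2=C(C1)CC[C@@H]1C(C)(C)CCC[C@@]21C | intermediate (not isolated)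
9 | ent-podocarp-8(14)-en-13-one, (5R,9R,10R), H9 anti to C10 methyl | O=C1C=C2CC[C@@H]3C(C)(C)CCC[C@@]3(C)[C@@H]2CC1 | intermediate
10 | 8,14-epoxy-ent-podocarpan-13-one, epoxide oxygen cis to H9 | O=C1[C@H]2O[C@]23CC[C@@H]4C(C)(C)CCC[C@@]4(C)[C@@H]3CC1 | intermediate
11 | p-toluenesulfonylhydrazone of 10 (C=N geometry not fixed) | Cc1ccc(cc1)S(=O)(=O)NN=C1[C@H]2O[C@]23CC[C@@H]4C(C)(C)CCC[C@@]4(C)[C@@H]3CC1 | intermediate (not isolated)
12 | 15,16,17-trinor-ent-labd-13-yn-8-one, (5R,9S,10R), side chain equatorial | O=C1CC[C@@H]2C(C)(C)CCC[C@@]2(C)[C@@H]1CCC#C | intermediate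
13 | 15,16-dinor-ent-labd-8(17)-en-13-yne, (5R,9R,10R) | C=C1CC[C@@H]2C(C)(C)CCC[C@@]2(C)[C@@H]1CCC#C | intermediate
14 | lithium acetylide of 13 | C=C1CC[C@@H]2C(C)(C)CCC[C@@]2(C)[C@@H]1CCC#C[Li] | intermediate (not isolated)
15 | 16-nor-ent-labd-8(17)-en-13-yn-15-oic acid | C=C1CC[C@@H]2C(C)(C)CCC[C@@]2(C)[C@@H]1CCC#CC(=O)O | intermediate
16 | (13Z)-13-iodo-16-nor-ent-labda-8(17),13-dien-15-oic acid | C=C1CC[C@@H]2C(C)(C)CCC[C@@]2(C)[C@@H]1CC/C(I)=C/C(=O)O | intermediate
17 | (tributylstannyl)methanol | CCCC[Sn](CCCC)(CCCC)CO | starting material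
18 | (acetoxymethyl)tributylstannane | CCCC[Sn](CCCC)(CCCC)COC(C)=O | intermediate
19 | (13Z)-16-acetoxy-ent-labda-8(17),13-dien-15-oic acid; (2Z)-3-(acetoxymethyl)-5-[(1R,4aR,8aR)-5,5,8a-trimethyl-2-methylidenedecahydronaphthalen-1-yl]pent-2-enoic acid | C=C1CC[C@@H]2C(C)(C)CCC[C@@]2(C)[C@@H]1CC/C(=C/C(=O)O)COC(C)=O | target

## Step count and risks

Total steps: 10 (nine on the main line plus one to make stannane 18). Longest linear sequence: 9 steps (steps 1–8 and 10).

The three steps most likely to fail:

Step 2. The chiral acid gives only about 75–90% ee with this substrate class, and some cyclisation ortho to OMe is possible. Enone 9 should be recrystallised to enantiopurity before going on; its crystallinity is expected, not confirmed. The fallback sets out from 4 and changes the initiating electrophile. An iodonium-initiated enantioselective cyclisation (N-iodosuccinimide with one equivalent of a BINOL-derived chiral phosphoramidite, toluene, −40 °C; then ClSO3H in 2-nitropropane at −78 °C to close ring B) gives 3-iodo-13-methoxy-ent-podocarpa-8,11,13-triene F1, with iodine equatorial. Radical deiodination with Bu3SnH and AIBN in benzene at 80 °C then returns to the route at 6.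

Step 6. The C8 ketone is hindered and enolisable, so the ylide may mainly enolise it. The fallback sets out from 12 and is a two-stage Peterson olefination. The weakly basic organocerium reagent from Me3SiCH2Li and CeCl3 (THF, −78 °C) adds to the carbonyl from the equatorial side to give 17-(trimethylsilyl)-15,16-dinor-ent-labd-13-yn-8-ol F2. Treatment with KH in THF at rt eliminates silanolate and returns to the route at 13.

Step 10. Zerovalent palladium may ionise the allylic acetate of the product, and the neighbouring carboxylic acid could then close the butenolide; transfer of CH2OAc from tin may also be slow. The fallback sets out from 13 and carries C15 at the aldehyde level through the coupling, so that no internal nucleophile is present. Lithium acetylide 14 is quenched with DMF to give 16-nor-ent-labd-8(17)-en-13-yn-15-al F3. NaI in AcOH at rt gives (13Z)-13-iodo-16-nor-ent-labda-8(17),13-dien-15-al F4. Stille coupling with 18 under the step 10 conditions gives (13Z)-16-acetoxy-ent-labda-8(17),13-dien-15-al F5. Pinnick oxidation (NaClO2, NaH2PO4, 2-methyl-2-butene, t-BuOH/H2O, 0 °C) then comes back to the route at 19.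

Further compounds

F1 | step 2 | 3-iodo-13-methoxy-ent-podocarpa-8,11,13-triene (iodine equatorial, cis to the C10 methyl) | COc1ccc2c(c1)CC[C@@H]1C(C)(C)[C@H](I)CC[C@@]21C
F2 | step 6 | 17-(trimethylsilyl)-15,16-dinor-ent-labd-13-yn-8-ol (hydroxyl axial, cis to the C10 methyl) | C[Si](C)(C)C[C@@]1(O)CC[C@@H]2C(C)(C)CCC[C@@]2(C)[C@@H]1CCC#C
F3 | step 10 | 16-nor-ent-labd-8(17)-en-13-yn-15-al | C=C1CC[C@@H]2C(C)(C)CCC[C@@]2(C)[C@@H]1CCC#CC=O
F4 | step 10 | (13Z)-13-iodo-16-nor-ent-labda-8(17),13-dien-15-al | C=C1CC[C@@H]2C(C)(C)CCC[C@@]2(C)[C@@H]1CC/C(I)=C/C=O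
F5 | step 10 | (13Z)-16-acetoxy-ent-labda-8(17),13-dien-15-al | C=C1CC[C@@H]2C(C)(C)CCC[C@@]2(C)[C@@H]1CC/C(=C/C=O)COC(C)=O
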